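The ratio [Z]/[L.X] tends to 0.61, so once the exchange between L.X and Z has come to rest, L.X holds 62.1% of the pool L.X + Z. This is the pool share, and the asked share is this number diminished by the X.L.X standing beside the pool.

    L + X → L.X (k1 = 0.0331 M⁻¹ min⁻¹)
    L + X → Q (k2 = 0.0195 M⁻¹ min⁻¹)
    X + L.X → X.L.X (k3 = 7.90 × 10⁻⁴ M⁻¹ min⁻¹)
    X + Q → X.L.X (k4 = 0.00508 M⁻¹ min⁻¹)
    X → G (k5 = 3.22 × 10⁻⁴ min⁻¹)
    J ⇌ L.X, rate k6*(cs6 - [L.X]) while solid is left; crystals form when [L.X] > cs6 (cs6 = 0.18 M, k6 = 0.0398 min⁻¹)
    L.X ⇌ Z (K7 = 0.61, k7 = 9.75 × 10⁻⁴ min⁻¹)

| flask | L | X | time |
|---|---|---|---|
| red | 0.37 M | 0.600 equiv | 30 h |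
| violet | 0.37 M | 1.20 equiv | 30 h |
| green | 0.37 M | 2.50 equiv | 30 h |
| ochre | 0.37 M | 5.00 equiv | 30 h |

- share of L.X in all that became L.X or X.L.X or Z for red, violet, green, ochre, in this order
- the course of these numbers from the first flask to the last (rises all the way / falls all the way / hardly changes / rises, then falls / falls, then rises)

- for L.X the J are counted in
- as a solid, counted per litre of solution: J
- "hardly changes" means that all values lie within two and a half points (for a concentration: within two and a half percent of the largest)
- run time (red): 30 h

The reckoning runs on red and in powers of ten. The exchange relaxes at its forward and backward constants together, 0.00257 min⁻¹, so over 30 h a departure from the pool share shrinks by 2.01 powers of ten, and a first estimate treats it as closed. In red X is the limiting reagent, and at the start L takes it up at 0.0195 min⁻¹, which stands 1.78 powers of ten above the decay of X at 3.22 × 10⁻⁴ min⁻¹. The estimate therefore lets the charge of X land on L, leaving 40.0% of L. That loss of L measures the exposure ∫[X]dt, and multiplying the exposure by the constants of the second additions gives 0.0138 for L.X and 0.0885 for Q. Mono adducts are born along the way, so on average they feel half of this exposure, and Q is born at 0.589 per L.X, which makes its route the heavier one. The X.L.X beside the pool then comes to 3.29% of it, and the share of red to 60.1%.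

The weak link is the closure of the exchange. Z starts from nothing, so after those powers of ten L.X still lies above the pool share by 0.372% of the pool, and the reforged figure for red is 60.4%. Richer charges expose the mono adducts longer, so the row should fall from flask to flask.

The forecast gives 60.5%, 51.5%, 29.6% and 13.4%, a course that falls all the way, in its words: “The share falls steadily as X.L.X takes over.”

The simulation gives 60.5%, 51.9%, 28.9% and 14.5%, a course that falls all the way, with red beside the reckoned 60.4%.

Red stands near its pool share because of the falling back of Z to L.X: the same flask with that return taken away shows 18.0% instead of 60.5%. Carried to violet, where X.L.X reaches 12.4% of the L charged, the pool share times the pool's part of the three species at 30.0 h, 82.8%, gives 51.4% beside the 51.9% of that flask.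

The numbers of this flask were drawn at random within sensible limits; no experiment stands behind them.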